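Time and temperature first: both flasks are read at 10 min. Eta stays at −40 °C with 0.330 equiv of reagent, while beta goes from −40 °C to −20 °C at 5.0 min and carries 1.00 equiv.

in all of them: solid substrate 0.25 M

|  | reagent | temperature | remark | time |
|---|---|---|---|---|
| north-west | 0.35 equiv (in portions, 3) | −45 °C | run made earlier; portions every 40 s |  |
| south-west | 0.56 equiv (in portions, 3) | −30 °C | run made earlier; portions every 40 s |  |
| north | 0.87 equiv (in portions, 3) | −45 °C | run made earlier; portions every 40 s |  |
| beta | 1.00 equiv (in portions, 3) |  | at −40 °C until 5.0 min, from then on at −20 °C; the portions of reagent follow each other after 40 s, the first at the start | 10 min |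
| eta | 0.330 equiv (in portions, 3) |  | at −40 °C throughout; the portions of reagent follow each other after 40 s, the first at the start | 10 min |

| run | time / min | product / % | solid substrate / % |
|---|---|---|---|
| north-west | 0.417 | 0 | 93.3 |
| north-west | 1.33 | 0.1 | 77.7 |
| north-west | 2.50 | 1.5 | 61.8 |
| north-west | 4.00 | 2.8 | 48.0 |
| north-west | 5.00 | 4.8 | 38.5 |
| south-west | 0.250 | 0 | 94.7 |
| south-west | 0.500 | 1.2 | 90.6 |
| south-west | 0.833 | 1.7 | 84.4 |
| south-west | 1.50 | 7.0 | 74.2 |
| south-west | 3.00 | 23.3 | 50.8 |
| north | 1.00 | 0 | 83.3 |
| north | 2.00 | 0.2 | 68.2 |
| north | 3.00 | 1.2 | 56.2 |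
| north | 4.00 | 3.4 | 45.4 |
| north | 5.00 | 4.6 | 36.1 |

(standard deviation of a reading: 0.5 percentage points)

- given per volume of solution although it is solid: solid substrate
- at the start none of the solid substrate is in solution
- what has only dissolved of solid substrate counts as not reacted

1. which one finishes higher in amount of product, in percent of the solid substrate charged ("neither" within 2 percentage points) (beta / eta / neither)
2. amount of product at the end, in percent of the solid substrate charged, beta
3. amount of product at the end, in percent of the solid substrate charged, eta

*What does the solid column give?* A clock for dissolving. Read as first order, it gives 0.191 min⁻¹ in the north-west run and 0.226 min⁻¹ in the south-west run, so I take their mean, k_d = 0.208 min⁻¹.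

*Does reagent set the product?* Not visibly: at −45 °C, the north-west and north runs differ by 0.2 percentage points at 5.00 min, with a scatter of 0.5 points.

*Then what feeds it?* Take P as what has left the solid and is not yet product, and k_p as the slope of product divided by P. In those two runs, between 4.00 min and 5.00 min, P averages 54.1 %, so k_p reads 0.0296 min⁻¹. The south-west run, between 1.50 min and 3.00 min, reads 0.486 min⁻¹.

*But nobody ran −20 °C.* True, and that is the weak spot. A straight line of ln k_p against temperature gives 0.0752 min⁻¹ at −40 °C, and, by extrapolation, 3.14 min⁻¹ at −20 °C.

*Your one number?* At −40 °C, k_p/k_d is 0.361. Call it the catch-up ratio D, the first-order constant of dissolved material becoming product over that of solid dissolving; time drops out. On these two first-order constants, a D far above one puts product close behind the dissolving, and a D below one leaves dissolved material standing. At −20 °C, D is 15.1, far above its value at −40 °C.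

*So?* In eta the reciprocal of k_p is 13.3 min, longer than the whole run, so dissolved material should still stand at the end. In the warm stretch of beta, by the extrapolation, it becomes 0.318 min, far shorter than that stretch, so I commit to beta ending higher.

The forecast, which puts numbers where I give an order, says beta, with 87 % (72 % to 93 %) for beta and 30 % (24 % to 33.5 %) for eta, and that in the warm stage “then dissolved material converts rapidly”.

The flasks give beta: beta 75.3 %, eta 43.5 %.

    intermediate C ⇌ intermediate D (K = 0.140, k = 0.00180 s⁻¹, Ea = 60.0 kJ mol⁻¹, ΔH = −58.0 kJ mol⁻¹)
    intermediate B → intermediate C (k = 0.00980 s⁻¹, Ea = 62.0 kJ mol⁻¹)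
    starting material → intermediate A (k = 0.00230 s⁻¹, Ea = 73.0 kJ mol⁻¹)
    solid substrate ⇌ starting material, rate k4*(cs4 - [starting material]) while solid is left; crystals form when [starting material] > cs4 (solubility = 0.200 M, k = 0.00410 s⁻¹)
    intermediate A → product (k = 0.0200 s⁻¹, Ea = 66.0 kJ mol⁻¹)
    starting material + reagent ⇌ intermediate B (K = 3.60 M⁻¹, k = 0.0140 M⁻¹ s⁻¹, Ea = 39.0 kJ mol⁻¹, ΔH = −39.0 kJ mol⁻¹)
    (constants at −40 °C)

At 10.0 min, eta, with D at 0.361, still holds 38.0 % of starting material, while beta, warmed since 5.0 min, holds 0 % of it and 24.3 % of intermediate C. Now keep eta as it is but hold it at −25 °C. On the same straight line, extended, D comes to 5.93, and the reciprocal of k_p to 0.809 min, far shorter than the run. That neighbouring flask ends with 0.0296 % of starting material, 7.74 % of intermediate C and 92.1 % of product.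

All runs are calculated for substances that don't exist; the scatter is artificial.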